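**Plan**

1. Numbering (used for every intermediate): C1 = tertiary carbinol carrying the crotonoyl carbons C2–C4; C5 = acyloxy CH; C6 = lactone O–CH; C7 = CH carrying C11 (C11, C12, C13 = lactone α-carbon, carbonyl, =CH2); C8 = CH2; C9 = CHOH; C10 = CHMe.
2. Enabling feature: in the cycloheptane, C5–C6–C7 is a contiguous three-carbon unit oxygenated at C5 and C6 (an α-alkoxy ketone at the C6 ketone level). C1 and C8 flank it, are joined to each other through C10–C9, and can share the C1 oxygen as an ether bridge, so that C1/C10/C9/C8 plus that oxygen are a furan. O–C1 and O–C5 lie on opposite ring faces.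
3. Cuts, last to first: ester C5–O; C2–C3; C11=C13; C9–O; C8–H (the C8–O bridge bond is restored); C10–CH3; lactone C6–O; C7–C11; then C1–C5 and C7–C8 together in a (4+3) cycloaddition of a 2-(silyloxymethyl)furan with a chiral 1-alkoxy-2-silyloxyallyl cation.
4. Forward order: the (4+3) step builds the seven-membered carbocycle as an 8-oxabicyclo[3.2.1]octenone (O bridges C1/C8). The γ-lactone is then closed on C6/C7, the C9–C10 bridge is oxidised and methylated, SmI2 cuts the oxygen bridge to the free cycloheptane, and the side chains come last.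
5. Stereochemistry: absolute sense from (R)-1-phenylethanol (auxiliary on the cation) and (S)-2-methylbutanoic acid. C1, C5 and C8 are set in the cycloaddition, C7 and C10 by exo attack on the bicycle, C6 by exo hydride attack followed by inversion in a Mitsunobu lactonisation, and C9 by hydride delivery from the C1 hydroxyl.

Key step: step 4

Assumption 1: the (R)-1-phenylethyl group is taken to induce the absolute sense drawn for 7; if it induces the opposite sense, (S)-1-phenylethanol is used and only the auxiliary descriptor changes.
Assumption 2: for step 8 the (+)-antipode of Ipc2BH (from (–)-α-pinene) is taken as the matched reagent; if the (–)-antipode proves matched, it replaces it and the product is the same.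

**Route**

Step 1
Reactants: 1 furfuryl alcohol
Product: 2 tert-butyl(furan-2-ylmethoxy)dimethylsilane
Conditions: t-BuMe2SiCl, imidazole, CH2Cl2, 0 °C to rt
Reagents that add atoms: tert-butyldimethylsilyl chloride, CC(C)(C)[Si](C)(C)Cl
Why: Imidazole-mediated silyl ether formation protects the primary alcohol with a group that should survive catalytic silyl triflate at low temperature; no stereocentre is formed.

Step 2
Reactants: 3 1,1-dimethoxypropan-2-one and 4 (R)-1-phenylethanol (3 equiv)
Product: 5 1,1-bis[(R)-1-phenylethoxy]propan-2-one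
Conditions: camphorsulfonic acid (cat.), cyclohexane, 50 °C, 5 Å molecular sieves to take up MeOH
Reagents that add atoms: none
Why: Acid-catalysed acetal exchange (transacetalisation), driven by removal of methanol, replaces both methoxy groups by the enantiopure alcohol, whose stereocentre is untouched because only acetal C–O bonds are broken.

Step 3
Reactants: 5 1,1-bis[(R)-1-phenylethoxy]propan-2-one
Product: 6 2-(triethylsilyloxy)acrolein bis[(R)-1-phenylethyl] acetal
Conditions: Et3SiOTf, Et3N, CH2Cl2, 0 °C
Reagents that add atoms: triethylsilyl triflate, CC[Si](CC)(CC)OS(=O)(=O)C(F)(F)F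
Why: Soft enolisation with a silyl triflate and a tertiary amine (silyl enol ether formation) should take place at the methyl group, the α-position not deactivated by two alkoxy groups, giving the 2-silyloxyacrolein acetal.

Step 4
Reactants: 6 2-(triethylsilyloxy)acrolein bis[(R)-1-phenylethyl] acetal and 2 tert-butyl(furan-2-ylmethoxy)dimethylsilane (1.5 equiv)
Product: 7 bicyclic ketone, 1-(tert-butyldimethylsilyloxymethyl)-2-[(R)-1-phenylethoxy]-8-oxabicyclo[3.2.1]oct-6-en-3-one; in target numbering O bridges C1 and C8, CH2OSi on C1, equatorial alkoxy on C5 (trans to the bridge), C6 = ketone, C9=C10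
Conditions: Me3SiOTf (0.1 equiv), CH2Cl2, –95 to –78 °C; pyridine quench
Reagents that add atoms: none
Why: Catalytic Me3SiOTf removes one 1-phenylethoxy group from 6 and leaves the W-shaped 1-alkoxy-2-(triethylsilyloxy)allyl cation, which adds across C2 and C5 of furan 2 in an asynchronous (4+3) cycloaddition of the oxyallyl-cation/furan type; loss of the triethylsilyl group from the adduct regenerates a silyl triflate and frees the C6 ketone. The electrophilic CH2 terminus (C7) should bond first to the unsubstituted, most nucleophilic furan α-carbon (C8), which fixes the regiochemistry, and the alkoxy enol ether carbon (C5) then attacks the substituted oxocarbenium carbon (C1). That second bond closes the cycloheptene by a 7-(enolendo)-exo-trig attack, which seen from the new oxane ring is a 6-endo-trig closure, both allowed. C1 and C8 are set together because the furan reacts on one face at both α-carbons, C5 comes out equatorial (trans to the oxygen bridge) from the compact transition state of the W cation, and the absolute sense follows from the (R)-1-phenylethyl group, whose phenyl ring covers one face of the cation. The step needs regio-, compact-versus-extended and facial selectivity, secured in turn by the polarisation of the cation against the 2-substituted furan, by the W geometry and by the auxiliary.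

Step 5
Reactants: 7 bicyclic ketone
Product: 8 keto ester, 7 carrying an axial CH2CO2Me on C7 (cis to the oxygen bridge)
Conditions: LiN(i-Pr)2, THF, –78 °C; BrCH2CO2Me, DMPU, –78 to –40 °C
Reagents that add atoms: methyl bromoacetate, COC(=O)CBr
Why: Kinetic deprotonation should occur at the C7 methylene and not at the alkoxy-bearing, neopentyl C5–H, and the lithium enolate is alkylated (enolate alkylation) on its exo face, syn to the oxygen bridge and away from the C9=C10 bridge, which places the acetate arm axial on C7.

Step 6
Reactants: 8 keto ester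
Product: 10 hydroxy acid with axial C6 OH (trans to the oxygen bridge) and axial C7 CH2CO2H, via hydroxy ester 9 (not isolated)
Conditions: LiBH(s-Bu)3, THF, –78 °C; then LiOH, H2O–MeOH, 0 °C to rt; 1 M HCl to pH 3
Reagents that add atoms: lithium hydroxide (aqueous), [Li+].[OH-]
Why: The bulky borohydride should reduce the C6 ketone (hydride reduction) from the exo face, as in the parent oxabicyclic ketones, giving the axial alcohol that is trans-diaxial to the C7 arm and so cannot lactonise, and the methyl ester is then saponified in the same flask (ester hydrolysis) when C7 is no longer α to a ketone.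

Step 7
Reactants: 10 hydroxy acid
Product: 11 tricyclic lactone, cis-fused γ-lactone between C6–O (now equatorial, cis to the oxygen bridge) and the C7 arm, C9=C10 intact
Conditions: PPh3, DIAD, THF (0.01 M), 0 °C to rt
Reagents that add atoms: none
Why: Mitsunobu lactonisation: the C6 hydroxyl is activated as its oxyphosphonium ion and displaced from the open exo face by the C7 carboxylate in a 5-exo-tet SN2 closure, so C6 is inverted to the configuration cis to the C7 arm, closure with retention being geometrically impossible for the trans-diaxial hydroxy acid.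

Step 8
Reactants: 11 tricyclic lactone
Product: 13 exo C9 alcohol (OH cis to the oxygen bridge; C10 = CH2), via organoborane 12 (not isolated)
Conditions: (+)-Ipc2BH, THF, –25 to 0 °C; then NaBO3·4H2O, H2O, rt
Reagents that add atoms: sodium perborate tetrahydrate (dimeric peroxoborate), [Na+].[Na+].O[B-]1(O)OO[B-](O)(O)OO1
Why: Brown hydroboration–oxidation of the strained C9=C10 bond proceeds by syn addition on the exo face, with boron expected at C9 because that carbon is remote from the quaternary bridgehead C1 and because the chiral dialkylborane, which distinguishes the two alkene carbons of oxabicyclic alkenes, is used in its matched form; oxidation with retention gives the exo alcohol.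

Step 9
Reactants: 13 exo C9 alcohol
Product: 14 C9 ketone
Conditions: Dess–Martin periodinane, CH2Cl2, rt
Reagents that add atoms: none
Why: Dess–Martin oxidation converts the secondary alcohol into the ketone under conditions that leave the lactone, the silyl ether and the benzylic ether alone; the C9 stereocentre is deliberately erased.

Step 10
Reactants: 14 C9 ketone
Product: 15 C10 exo-methyl ketone (methyl cis to the oxygen bridge)
Conditions: LiN(SiMe3)2 (1.0 equiv), THF, –78 °C; MeI, –78 to –30 °C
Reagents that add atoms: iodomethane, CI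
Why: The ketone, several pKa units more acidic than the lactone and unable to enolise toward the bridgehead C8, should be deprotonated at C10 only, and the enolate is methylated (enolate alkylation) from the exo face; the remaining endo C10–H is shielded, which guards against a second methylation.

Step 11
Reactants: 15 C10 exo-methyl ketone
Product: 16 ketol, monocyclic cycloheptanone with free tertiary C1 OH, C8 = CH2, C9 ketone, lactone and C5 auxiliary intact
Conditions: SmI2 (2.5 equiv), THF–MeOH, –78 °C; aq. NH4Cl
Reagents that add atoms: none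
Why: SmI2 transfers two electrons to the α-alkoxy ketone (reductive cleavage of an α-heterosubstituted ketone), the bridge C8–O bond being aligned with the ketyl, so the bridge is cut, C8 becomes CH2 after protonation of the samarium enolate by methanol, and C1 keeps its oxygen with unchanged configuration.

Step 12
Reactants: 16 ketol
Product: 17 anti-1,3-diol (C9 OH trans to C1 OH)
Conditions: Me4NBH(OAc)3, MeCN–AcOH, –30 °C
Reagents that add atoms: none
Why: Evans–Saksena reduction: the C1 hydroxyl exchanges onto boron and delivers hydride intramolecularly to the C9 carbonyl on the face it occupies, so the new C9 hydroxyl comes out trans (1,3-anti) to the C1 hydroxyl.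

Step 13
Reactants: 17 anti-1,3-diol
Product: 18 C9 tert-butyldimethylsilyl ether (C1 OH free)
Conditions: t-BuMe2SiOTf (1.1 equiv), 2,6-lutidine, CH2Cl2, –78 °C
Reagents that add atoms: tert-butyldimethylsilyl triflate, CC(C)(C)[Si](C)(C)OS(=O)(=O)C(F)(F)F
Why: Silyl triflate silylation at low temperature with one equivalent should select the secondary C9 hydroxyl over the tertiary, neopentyl C1 hydroxyl.

Step 14
Reactants: 18 C9 silyl ether
Product: 19 C1,C5-diol (auxiliary removed)
Conditions: H2 (1 atm), Pd(OH)2/C, EtOAc, rt
Reagents that add atoms: none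
Why: Hydrogenolysis of the benzylic C–O bond removes the 1-phenylethyl auxiliary as ethylbenzene at a stage where the molecule has no C=C bond, and the silyl ethers and the lactone are inert to it.

Step 15
Reactants: 19 C1,C5-diol
Product: 22 α-methylene lactone (C11=C13), via Mannich base 20 (not isolated), via ammonium iodide 21 (not isolated)
Conditions: LiN(i-Pr)2 (3.3 equiv), THF, –78 to –40 °C; [Me2N=CH2]I, –78 °C to rt; water quench; then MeI, MeOH, rt; then aq. NaHCO3, CH2Cl2, rt
Reagents that add atoms: dimethylmethyleneammonium iodide (Eschenmoser's salt), C=[N+](C)C.[I-]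
Why: α-Methylenation of the lactone by the Mannich route: after the two hydroxyls are deprotonated, the C11 lithium enolate adds to the iminium salt, and exhaustive methylation followed by Hofmann-type elimination of trimethylamine installs the exocyclic double bond, in which the C11 stereocentre of the intermediates is lost.

Step 16
Reactants: 22 α-methylene lactone and 23 (S)-2-methylbutanoic acid
Product: 24 C5 (S)-2-methylbutanoate
Conditions: DCC, DMAP (0.2 equiv), CH2Cl2, 0 °C to rt
Reagents that add atoms: none
Why: Steglich esterification acylates the secondary C5 hydroxyl while the tertiary C1 hydroxyl stays free, and the α-stereocentre of the acid should be carried over unchanged under carbodiimide/DMAP activation at low temperature.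

Step 17
Reactants: 24 C5 ester
Product: 25 primary alcohol at C2 (C9 silyl ether kept)
Conditions: HF·pyridine, pyridine, THF, 0 °C
Reagents that add atoms: none
Why: Buffered HF·pyridine cleaves the primary silyl ether faster than the hindered secondary one at C9 (selective desilylation), freeing only the C2 hydroxyl.

Step 18
Reactants: 25 primary alcohol
Product: 26 α-hydroxy aldehyde (C2 = CHO), used crude
Conditions: IBX, DMSO, rt
Reagents that add atoms: none
Why: IBX oxidation takes the primary alcohol to the aldehyde and, as with other 1,2-diols, should not cleave the bond to the adjacent tertiary carbinol.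

Step 19
Reactants: 26 α-hydroxy aldehyde
Product: 27 allylic alcohol, C2 carbinol carrying the (E)-propenyl group (both C2 epimers)
Conditions: (E)-1-bromoprop-1-ene, CrCl2 (excess), NiCl2 (cat.), DMF, rt
Reagents that add atoms: (E)-1-bromoprop-1-ene, C/C=C/Br
Why: Nozaki–Hiyama–Kishi coupling: the alkenylchromium species formed under nickel catalysis adds only to the aldehyde, tolerating the free hydroxyl, the ester and the α-methylene lactone, and keeps the E geometry; the new C2 carbinol centre is removed in the next step.

Step 20
Reactants: 27 allylic alcohol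
Product: 28 enone (crotonoyl on C1, C9 silyl ether)
Conditions: IBX, DMSO, rt
Reagents that add atoms: none
Why: IBX oxidation of the allylic alcohol gives the conjugated enone without cleaving the vicinal tertiary alcohol, and the C2 stereocentre disappears.

Step 21
Reactants: 28 enone
Product: 29 target CNP0331957.1
Conditions: HF·pyridine, THF, 0 °C to rt
Reagents that add atoms: none
Why: Desilylation with HF·pyridine removes the remaining secondary silyl ether under mildly acidic conditions that should spare the enone, the ester and the α-methylene lactone.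

**Compound list**

1 | furfuryl alcohol | OCc1ccco1 | starting material
2 | tert-butyl(furan-2-ylmethoxy)dimethylsilane | CC(C)(C)[Si](C)(C)OCc1ccco1 | intermediate
3 | 1,1-dimethoxypropan-2-one | COC(OC)C(C)=O | starting material
4 | (R)-1-phenylethanol | C[C@@H](O)c1ccccc1 | starting material
5 | 1,1-bis[(R)-1-phenylethoxy]propan-2-one | CC(=O)C(O[C@H](C)c1ccccc1)O[C@H](C)c1ccccc1 | intermediate
6 | 2-(triethylsilyloxy)acrolein bis[(R)-1-phenylethyl] acetal | C=C(O[Si](CC)(CC)CC)C(O[C@H](C)c1ccccc1)O[C@H](C)c1ccccc1 | intermediate
7 | 1-(silyloxymethyl)-2-[(R)-1-phenylethoxy]-8-oxabicyclo[3.2.1]oct-6-en-3-one, alkoxy equatorial | O=C1C[C@H]2C=C[C@@](O2)(CO[Si](C)(C)C(C)(C)C)[C@H]1O[C@H](C)c3ccccc3 | intermediate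
8 | keto ester, axial CH2CO2Me on C7 | O=C1[C@H](CC(=O)OC)[C@H]2C=C[C@@](O2)(CO[Si](C)(C)C(C)(C)C)[C@H]1O[C@H](C)c3ccccc3 | intermediate
9 | hydroxy ester, axial C6 OH | O[C@H]1[C@H](CC(=O)OC)[C@H]2C=C[C@@](O2)(CO[Si](C)(C)C(C)(C)C)[C@H]1O[C@H](C)c3ccccc3 | intermediate (not isolated)
10 | hydroxy acid, axial C6 OH, axial C7 CH2CO2H | O[C@H]1[C@H](CC(=O)O)[C@H]2C=C[C@@](O2)(CO[Si](C)(C)C(C)(C)C)[C@H]1O[C@H](C)c3ccccc3 | intermediate
11 | tricyclic lactone, cis-fused at C6/C7, C9=C10 | O=C1C[C@H]2[C@@H](O1)[C@H](O[C@H](C)c4ccccc4)[C@]3(CO[Si](C)(C)C(C)(C)C)C=C[C@H]2O3 | intermediate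
12 | exo C9 diisopinocampheylborane of 11 | O=C1C[C@H]2[C@@H](O1)[C@H](O[C@H](C)c4ccccc4)[C@]3(CO[Si](C)(C)C(C)(C)C)C[C@@H](B([C@H]5C[C@H]6C[C@@H]([C@@H]5C)C6(C)C)[C@H]7C[C@H]8C[C@@H]([C@@H]7C)C8(C)C)[C@H]2O3 | intermediate (not isolated)
13 | exo C9 alcohol | O=C1C[C@H]2[C@@H](O1)[C@H](O[C@H](C)c4ccccc4)[C@]3(CO[Si](C)(C)C(C)(C)C)C[C@@H](O)[C@H]2O3 | intermediate
14 | C9 ketone | O=C1C[C@H]2[C@@H](O1)[C@H](O[C@H](C)c4ccccc4)[C@]3(CO[Si](C)(C)C(C)(C)C)CC(=O)[C@H]2O3 | intermediate
15 | C10 exo-methyl C9 ketone | O=C1C[C@H]2[C@@H](O1)[C@H](O[C@H](C)c4ccccc4)[C@]3(CO[Si](C)(C)C(C)(C)C)[C@@H](C)C(=O)[C@H]2O3 | intermediate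
16 | ketol: cycloheptanone, C1 OH, C9 ketone | C1C(=O)O[C@@H]2[C@H]1CC(=O)[C@H](C)[C@@](O)(CO[Si](C)(C)C(C)(C)C)[C@H]2O[C@H](C)c3ccccc3 | intermediate
17 | anti-1,3-diol (C1 OH, C9 OH) | C1C(=O)O[C@@H]2[C@H]1C[C@@H](O)[C@H](C)[C@@](O)(CO[Si](C)(C)C(C)(C)C)[C@H]2O[C@H](C)c3ccccc3 | intermediate
18 | C9 tert-butyldimethylsilyl ether | C1C(=O)O[C@@H]2[C@H]1C[C@@H](O[Si](C)(C)C(C)(C)C)[C@H](C)[C@@](O)(CO[Si](C)(C)C(C)(C)C)[C@H]2O[C@H](C)c3ccccc3 | intermediate
19 | C1,C5-diol | C1C(=O)O[C@@H]2[C@H]1C[C@@H](O[Si](C)(C)C(C)(C)C)[C@H](C)[C@@](O)(CO[Si](C)(C)C(C)(C)C)[C@H]2O | intermediate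
20 | Mannich base, CH2NMe2 on C11 (C11 epimers) | CN(C)CC1C(=O)O[C@@H]2[C@H]1C[C@@H](O[Si](C)(C)C(C)(C)C)[C@H](C)[C@@](O)(CO[Si](C)(C)C(C)(C)C)[C@H]2O | intermediate (not isolated)
21 | trimethylammonium iodide of 20 (C11 epimers) | C[N+](C)(C)CC1C(=O)O[C@@H]2[C@H]1C[C@@H](O[Si](C)(C)C(C)(C)C)[C@H](C)[C@@](O)(CO[Si](C)(C)C(C)(C)C)[C@H]2O.[I-] | intermediate (not isolated)
22 | α-methylene lactone | C=C1C(=O)O[C@@H]2[C@H]1C[C@@H](O[Si](C)(C)C(C)(C)C)[C@H](C)[C@@](O)(CO[Si](C)(C)C(C)(C)C)[C@H]2O | intermediate
23 | (S)-2-methylbutanoic acid | CC[C@H](C)C(=O)O | starting material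
24 | C5 (S)-2-methylbutanoate | C=C1C(=O)O[C@@H]2[C@H]1C[C@@H](O[Si](C)(C)C(C)(C)C)[C@H](C)[C@@](O)(CO[Si](C)(C)C(C)(C)C)[C@H]2OC(=O)[C@@H](C)CC | intermediate
25 | primary alcohol at C2 | C=C1C(=O)O[C@@H]2[C@H]1C[C@@H](O[Si](C)(C)C(C)(C)C)[C@H](C)[C@@](O)(CO)[C@H]2OC(=O)[C@@H](C)CC | intermediate
26 | α-hydroxy aldehyde | C=C1C(=O)O[C@@H]2[C@H]1C[C@@H](O[Si](C)(C)C(C)(C)C)[C@H](C)[C@@](O)(C=O)[C@H]2OC(=O)[C@@H](C)CC | intermediate
27 | (E)-propenyl carbinol (C2 epimers) | C=C1C(=O)O[C@@H]2[C@H]1C[C@@H](O[Si](C)(C)C(C)(C)C)[C@H](C)[C@@](O)(C(O)/C=C/C)[C@H]2OC(=O)[C@@H](C)CC | intermediate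
28 | enone, C9 silyl ether | C=C1C(=O)O[C@@H]2[C@H]1C[C@@H](O[Si](C)(C)C(C)(C)C)[C@H](C)[C@@](O)(C(=O)/C=C/C)[C@H]2OC(=O)[C@@H](C)CC | intermediate
29 | CNP0331957.1 | C=C1C(=O)O[C@@H]2[C@H]1C[C@@H](O)[C@H](C)[C@@](O)(C(=O)/C=C/C)[C@H]2OC(=O)[C@@H](C)CC | target

**Step count and risks**

Total: 21 steps. Longest linear sequence: 20 steps (3 to 29, steps 2–21); the furan branch (steps 1 and 4–21) is 19 steps.

Steps most likely to fail:

1. Step 7 (inverting lactonisation). The activated axial C6 oxygen may be lost by E2 toward C5, whose hydrogen is anti-periplanar, or the flanked, endo-facing hydroxyl may not be activated at all, so that no backside attack by the carboxylate occurs. Fallback: invert C6 with a small external oxygen nucleophile and close the lactone with retention. It sets out from hydroxy ester 9, isolated for this purpose by a neutral work-up of the reduction in step 6. Triflic anhydride and pyridine in CH2Cl2 at –30 °C give the C6 triflate F1. Tetrabutylammonium nitrite in DMF (Lattrell–Dax inversion) gives the nitrite ester F2, which is hydrolysed on aqueous work-up to the equatorial C6 alcohol F3. This alcohol is cis to the C7 arm and lactonises with pyridinium tosylate, rejoining the route at 11.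

2. Step 15 (methylenation of the unprotected diol lactone). Enolisation of a lactone that already carries two lithium alkoxides may be incomplete through aggregation, and silyl migration or O-alkylation by the iminium salt may intervene. Fallback: carboxylation followed by decarboxylative Mannich methylenation, which needs no amide base. It sets out from 19. MeOMgOCO2Me (methyl magnesium carbonate) in DMF at 120 °C, then cold dilute HCl, gives the α-carboxy lactone F4. Aqueous formaldehyde and diethylamine in NaOAc/AcOH form the Mannich acid F5, which loses CO2 and diethylamine on warming and rejoins the route at 22.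

3. Step 11 (scission of the oxygen bridge). Retro-aldol ring opening, dehydration or C10 epimerisation of the β-hydroxy ketone may occur while it sits as a trivalent samarium alkoxide or during its isolation. Fallback: the ketol is not isolated; scission and carbonyl reduction are merged, and C9 is set by a samarium chelate instead of by borohydride delivery. It sets out from 15. Excess SmI2 (about 5 equiv) in THF–MeOH is added at –78 °C and the mixture is warmed to 0 °C, so that the samarium-bound ketol is reduced in the same flask, anti to the C1 oxygen. The fallback rejoins the route at 17 and makes no new compound (entry F0).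

**Further compounds**

F1 | step 7 | C6 triflate of hydroxy ester 9 (axial) | O=S(=O)(O[C@H]1[C@H](CC(=O)OC)[C@H]2C=C[C@@](O2)(CO[Si](C)(C)C(C)(C)C)[C@H]1O[C@H](C)c3ccccc3)C(F)(F)F
F2 | step 7 | C6 nitrite ester, inverted (equatorial) | O=NO[C@@H]1[C@H](CC(=O)OC)[C@H]2C=C[C@@](O2)(CO[Si](C)(C)C(C)(C)C)[C@H]1O[C@H](C)c3ccccc3
F3 | step 7 | C6-epimeric (equatorial) hydroxy ester | O[C@@H]1[C@H](CC(=O)OC)[C@H]2C=C[C@@](O2)(CO[Si](C)(C)C(C)(C)C)[C@H]1O[C@H](C)c3ccccc3
F0 | step 11 | none | none
F4 | step 15 | α-carboxy lactone (C11 epimers) | OC(=O)C1C(=O)O[C@@H]2[C@H]1C[C@@H](O[Si](C)(C)C(C)(C)C)[C@H](C)[C@@](O)(CO[Si](C)(C)C(C)(C)C)[C@H]2O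
F5 | step 15 | α-carboxy-α-(diethylaminomethyl) lactone (C11 epimers) | CCN(CC)CC1(C(=O)O)C(=O)O[C@@H]2[C@H]1C[C@@H](O[Si](C)(C)C(C)(C)C)[C@H](C)[C@@](O)(CO[Si](C)(C)C(C)(C)C)[C@H]2O
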